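**Retrosynthetic overview**

1. The target comes from hydrolysis of a 4-chloropyridine; the C4 carbonyl of the pyridone is carried through the route as C–Cl.
2. The carbocycle (ring B) is closed last, at the C8–C8a bond, by a ring-closing Minisci acylation of a γ-pyridyl aldehyde (the proposed new step).
3. The aldehyde, its C4a–C5 bond and the C5 stereocentre come from an enantioselective redox-relay oxidative Heck arylation of (E)-9-phenylnon-3-en-1-ol with a pyridin-3-ylboronic acid.
4. The boronic acid comes from commercial 3-methoxy-2-methylpyridin-4(1H)-one (iodination, POCl3, I/Mg exchange–borylation); the alkenol comes from but-3-yn-1-ol and (5-bromopentyl)benzene, then LiAlH4.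
5. Ring order: the heterocycle (ring A) is bought intact; ring B is formed onto it in the penultimate step.

Assumption: the facial sense of the pyridine–oxazoline/palladium catalyst in step 6 is taken by analogy with simpler aryl partners; the route is written with the (S)-ligand, and if aldehyde 12 proves to be the antipode the (R)-ligand is used with nothing else changed.

**Step 1**
Reactants: 1 3-methoxy-2-methylpyridin-4(1H)-one
Product: 2 5-iodo-3-methoxy-2-methylpyridin-4(1H)-one
Conditions: NIS (1.1 equiv), DMF, rt to 50 °C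
Reagents that add atoms: N-iodosuccinimide, O=C1CCC(=O)N1I
Why: Electrophilic aromatic iodination of the vinylogous amide, which goes to C5 because it is the only free carbon next to the carbonyl (enaminone β-position), C6 next to nitrogen being electron-poor.

**Step 2**
Reactants: 2 5-iodo-3-methoxy-2-methylpyridin-4(1H)-one
Product: 3 4-chloro-5-iodo-3-methoxy-2-methylpyridine
Conditions: POCl3 (neat), 95 °C; then ice, aq. NaOH to pH 8
Reagents that add atoms: phosphoryl chloride, O=P(Cl)(Cl)Cl
Why: Deoxychlorination of a 4-pyridone (O-phosphorylation, then addition–elimination by chloride at C4) is the standard route to 4-chloropyridines and leaves the C–I bond intact.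

**Step 3**
Reactants: 3 4-chloro-5-iodo-3-methoxy-2-methylpyridine
Product: 6 (4-chloro-5-methoxy-6-methylpyridin-3-yl)boronic acid, via pyridylmagnesium chloride 4 (not isolated), via dimethyl pyridylboronate 5 (not isolated)
Conditions: i-PrMgCl·LiCl (1.1 equiv), THF, −40 °C; B(OMe)3 (1.5 equiv), −40 °C to rt; aq. HCl to pH 6
Reagents that add atoms: trimethyl borate, COB(OC)OC; water, O
Why: Iodine–magnesium exchange is fast and selective for C–I at −40 °C (C–Cl untouched and no pyridyne formation at this temperature), and borylation of the Grignard followed by hydrolysis gives the boronic acid.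

**Step 4**
Reactants: 7 but-3-yn-1-ol; 8 (5-bromopentyl)benzene
Product: 10 9-phenylnon-3-yn-1-ol, via dilithio butynolate 9 (not isolated)
Conditions: n-BuLi (2.1 equiv), THF, −78 to 0 °C; then 8, DMPU, 0 °C to rt
Reagents that add atoms: none
Why: SN2 alkylation of the alkynol dianion, which takes place at carbon because the acetylide is far more nucleophilic than the lithium alkoxide.

**Step 5**
Reactants: 10 9-phenylnon-3-yn-1-ol
Product: 11 (E)-9-phenylnon-3-en-1-ol
Conditions: LiAlH4 (3 equiv), diglyme/THF, 130 °C; aq. work-up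
Reagents that add atoms: none
Why: Hydroxyl-directed trans-hydroalumination of the homopropargylic alcohol followed by protonolysis with retention gives the (E)-alkene only.

**Step 6**
Reactants: 6 (4-chloro-5-methoxy-6-methylpyridin-3-yl)boronic acid; 11 (E)-9-phenylnon-3-en-1-ol
Product: 12 (4S)-4-(4-chloro-5-methoxy-6-methylpyridin-3-yl)-9-phenylnonanal
Conditions: 6 (2.5 equiv), Pd(MeCN)2(OTs)2 (6 mol %), Cu(OTf)2 (6 mol %), (S)-4-tert-butyl-2-[5-(trifluoromethyl)pyridin-2-yl]-4,5-dihydrooxazole (13 mol %), 3 Å MS, O2 (1 atm), DMF, rt, 24 h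
Reagents that add atoms: none
Why: Enantioselective redox-relay oxidative Heck reaction, in which the aryl–palladium species formed by transmetalation adds across the (E)-alkene with aryl going to the carbon remote from the hydroxyl, the chiral pyridine–oxazoline ligand on cationic divalent palladium selecting the alkene face and so setting the (4S) centre, after which palladium walks along the chain by β-hydride elimination/re-insertion to the carbinol carbon and leaves as the aldehyde while O2/Cu(OTf)2 reoxidise the metal.

**Step 7**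
Reactants: 12 (4S)-4-(4-chloro-5-methoxy-6-methylpyridin-3-yl)-9-phenylnonanal
Product: 13 (5S)-4-chloro-3-methoxy-2-methyl-5-(5-phenylpentyl)-6,7-dihydroquinolin-8(5H)-one
Conditions: TFA (2 equiv), FeSO4·7H2O (20 mol %), t-BuOOH (70% aq., 3 equiv, slow addition), degassed MeCN/H2O (4:1), 0.02 M, Ar, 0 °C to rt
Reagents that add atoms: none
Why: Proposed new method: a ring-closing Minisci acylation in which tert-butoxyl radical (from t-BuOOH and divalent iron) abstracts the weak, hydridic formyl C–H of 12 to give a nucleophilic acyl radical that attacks the only free carbon next to N+ of its own protonated pyridine (the future C8a; the other position flanking the tether is blocked by Cl) through a six-membered transition state, after which trivalent iron oxidises the adduct and loss of H+ rearomatises to the fused 2-acylpyridine without touching the remote stereocentre (its C–H sits on an electron-poor pyridinium and is polarity-mismatched for the electrophilic oxyl radical); the closest known reactions are the intermolecular Minisci acylation of protonated pyridines with aldehydes and aroyl-radical ring closures onto azines giving azafluorenones, whereas closure of an aliphatic acyl radical to a saturated six-membered ketone ring on a pyridine has not been shown.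

**Step 8**
Reactants: 13 (5S)-4-chloro-3-methoxy-2-methyl-5-(5-phenylpentyl)-6,7-dihydroquinolin-8(5H)-one
Product: 14 (5S)-3-methoxy-2-methyl-5-(5-phenylpentyl)-5,6,7,8-tetrahydroquinoline-4,8(1H)-dione
Conditions: 6 M aq. HCl/1,4-dioxane (1:1), 100 °C, sealed tube; then pH 7
Reagents that add atoms: water, O
Why: Nucleophilic aromatic substitution (addition–elimination) of chloride by water on the N-protonated 4-chloropyridine, followed by tautomerisation to the 4-pyridone, with the 3-methoxy group and the C5 centre (not α to either carbonyl) unaffected.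

**Compound list**

1 | 3-methoxy-2-methylpyridin-4(1H)-one | COc1c(C)[nH]ccc1=O | starting material
2 | 5-iodo-3-methoxy-2-methylpyridin-4(1H)-one | COc1c(C)[nH]cc(I)c1=O | intermediate
3 | 4-chloro-5-iodo-3-methoxy-2-methylpyridine | COc1c(C)ncc(I)c1Cl | intermediate
4 | (4-chloro-5-methoxy-6-methylpyridin-3-yl)magnesium chloride | COc1c(C)ncc([Mg]Cl)c1Cl | intermediate
5 | dimethyl (4-chloro-5-methoxy-6-methylpyridin-3-yl)boronate | COc1c(C)ncc(B(OC)OC)c1Cl | intermediate
6 | (4-chloro-5-methoxy-6-methylpyridin-3-yl)boronic acid | COc1c(C)ncc(B(O)O)c1Cl | intermediate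
7 | but-3-yn-1-ol | OCCC#C | starting material
8 | (5-bromopentyl)benzene | BrCCCCCc1ccccc1 | starting material
9 | lithium 4-lithiobut-3-yn-1-olate | [Li]OCCC#C[Li] | intermediate
10 | 9-phenylnon-3-yn-1-ol | OCCC#CCCCCCc1ccccc1 | intermediate
11 | (E)-9-phenylnon-3-en-1-ol | OCC/C=C/CCCCCc1ccccc1 | intermediate
12 | (4S)-4-(4-chloro-5-methoxy-6-methylpyridin-3-yl)-9-phenylnonanal | COc1c(C)ncc(c1Cl)[C@@H](CCCCCc1ccccc1)CCC=O | intermediate
13 | (5S)-4-chloro-3-methoxy-2-methyl-5-(5-phenylpentyl)-6,7-dihydroquinolin-8(5H)-one | COc1c(C)nc2c(c1Cl)[C@@H](CCCCCc1ccccc1)CCC2=O | intermediate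
14 | (5S)-3-methoxy-2-methyl-5-(5-phenylpentyl)-5,6,7,8-tetrahydroquinoline-4,8(1H)-dione (CNP0533270.1) | COc1c(C)[nH]c2c(c1=O)[C@@H](CCCCCc1ccccc1)CCC2=O | target

**Step count and risks**

Total steps: 8. Longest linear sequence: 6 (steps 1, 2, 3, 6, 7, 8); steps 4 and 5 make the alkenol side branch.

The three steps most likely to fail:

**Step 7 (the proposed new ring closure).** The risks are acylation of a second molecule, oxidation of the aldehyde to the acid, and hydrogen abstraction at the benzylic CH2 of the side chain. The fallback uses known chemistry, sets out from 12 and comes back at 13. Pinnick oxidation (NaClO2, NaH2PO4, 2-methylbut-2-ene, t-BuOH/H2O) gives (4S)-4-(4-chloro-5-methoxy-6-methylpyridin-3-yl)-9-phenylnonanoic acid F5. Coupling with N,O-dimethylhydroxylamine hydrochloride (EDC·HCl, HOBt, i-Pr2NEt, CH2Cl2) gives the Weinreb amide (4S)-4-(4-chloro-5-methoxy-6-methylpyridin-3-yl)-N-methoxy-N-methyl-9-phenylnonanamide F6. mCPBA in CH2Cl2 gives the pyridine N-oxide (4S)-4-(4-chloro-5-methoxy-6-methyl-1-oxidopyridin-1-ium-3-yl)-N-methoxy-N-methyl-9-phenylnonanamide F7. Deoxygenative bromination at the only free carbon next to nitrogen (Ts2O, n-Bu4NBr, CH2Cl2, rt) gives (4S)-4-(2-bromo-4-chloro-5-methoxy-6-methylpyridin-3-yl)-N-methoxy-N-methyl-9-phenylnonanamide F8. Bromine–lithium exchange (n-BuLi, THF, −95 °C) gives (4S)-4-(4-chloro-2-lithio-5-methoxy-6-methylpyridin-3-yl)-N-methoxy-N-methyl-9-phenylnonanamide F9, which closes onto the Weinreb amide (Parham cyclisation) and gives 13 on aqueous work-up.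

**Step 6 (stereocentre and C4a–C5 bond).** The basic pyridine nitrogen may bind the cationic palladium catalyst, and site selectivity or enantiomeric excess may be lower than with simple arylboronic acids. The fallback sets out from 3 and comes back at 12. Stille coupling of 3 with (E)-3-(tributylstannyl)prop-2-en-1-ol (Pd(PPh3)4, CuI, CsF, DMF, 45 °C) gives (E)-3-(4-chloro-5-methoxy-6-methylpyridin-3-yl)prop-2-en-1-ol F1. SOCl2 in CH2Cl2 at 0 °C gives 4-chloro-5-[(E)-3-chloroprop-1-en-1-yl]-3-methoxy-2-methylpyridine F2. Copper-catalysed asymmetric allylic alkylation (SN2′; CuBr·SMe2 3 mol %, chiral phosphoramidite ligand, CH2Cl2, −78 °C) with (5-phenylpentyl)magnesium bromide F3 (made from 8 and magnesium in Et2O) gives 4-chloro-3-methoxy-2-methyl-5-[(3S)-8-phenyloct-1-en-3-yl]pyridine F4. Linear-selective hydroformylation (Rh(acac)(CO)2, Xantphos, CO/H2 1:1, toluene, 80 °C) gives 12.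

**Step 8 (unmasking the pyridone).** The chloride is flanked by the methoxy group and the ring fusion, so acid hydrolysis may be slow and need forcing conditions. The fallback sets out from 13 and comes back at 14. Displacement with commercial sodium benzyloxide (1 M in benzyl alcohol; THF, 0 °C to rt) gives (5S)-4-(benzyloxy)-3-methoxy-2-methyl-5-(5-phenylpentyl)-6,7-dihydroquinolin-8(5H)-one F10. Hydrogenolysis (H2 1 atm, 10% Pd/C, EtOAc, rt, stopped at full conversion of the ether) gives 14.

**Further compounds**

F1 | step 6 | (E)-3-(4-chloro-5-methoxy-6-methylpyridin-3-yl)prop-2-en-1-ol | COc1c(C)ncc(/C=C/CO)c1Cl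
F2 | step 6 | 4-chloro-5-[(E)-3-chloroprop-1-en-1-yl]-3-methoxy-2-methylpyridine | COc1c(C)ncc(/C=C/CCl)c1Cl
F3 | step 6 | (5-phenylpentyl)magnesium bromide | Br[Mg]CCCCCc1ccccc1
F4 | step 6 | 4-chloro-3-methoxy-2-methyl-5-[(3S)-8-phenyloct-1-en-3-yl]pyridine | COc1c(C)ncc(c1Cl)[C@@H](CCCCCc1ccccc1)C=C
F5 | step 7 | (4S)-4-(4-chloro-5-methoxy-6-methylpyridin-3-yl)-9-phenylnonanoic acid | COc1c(C)ncc(c1Cl)[C@@H](CCCCCc1ccccc1)CCC(=O)O
F6 | step 7 | (4S)-4-(4-chloro-5-methoxy-6-methylpyridin-3-yl)-N-methoxy-N-methyl-9-phenylnonanamide | COc1c(C)ncc(c1Cl)[C@@H](CCCCCc1ccccc1)CCC(=O)N(C)OC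
F7 | step 7 | (4S)-4-(4-chloro-5-methoxy-6-methyl-1-oxidopyridin-1-ium-3-yl)-N-methoxy-N-methyl-9-phenylnonanamide | COc1c(C)[n+]([O-])cc(c1Cl)[C@@H](CCCCCc1ccccc1)CCC(=O)N(C)OC
F8 | step 7 | (4S)-4-(2-bromo-4-chloro-5-methoxy-6-methylpyridin-3-yl)-N-methoxy-N-methyl-9-phenylnonanamide | COc1c(C)nc(Br)c(c1Cl)[C@@H](CCCCCc1ccccc1)CCC(=O)N(C)OC
F9 | step 7 | (4S)-4-(4-chloro-2-lithio-5-methoxy-6-methylpyridin-3-yl)-N-methoxy-N-methyl-9-phenylnonanamide | COc1c(C)nc([Li])c(c1Cl)[C@@H](CCCCCc1ccccc1)CCC(=O)N(C)OC
F10 | step 8 | (5S)-4-(benzyloxy)-3-methoxy-2-methyl-5-(5-phenylpentyl)-6,7-dihydroquinolin-8(5H)-one | COc1c(C)nc2c(c1OCc1ccccc1)[C@@H](CCCCCc1ccccc1)CCC2=O
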